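## Structural features

The target is a flavone: ring A is fused to the pyranone ring C through C4a–C8a, and ring B is attached at C2 through the C2–C1' bond. Ring C carries the only methyl ether of the molecule at C3, next to the C4 carbonyl. Ring A has the phloroglucinol pattern (O1, 5-OH, 7-OH) with a 3-methylbut-2-enyl chain at C8, and ring B is a catechol (3'-OH, 4'-OH) with a second such chain at C5', ortho to the 4'-OH. There is no stereocentre and no stereogenic double bond, so every problem is one of position and not of configuration. The fragile parts are the two ortho-prenylphenol units (C8 chain/7-OH and C5' chain/4'-OH), which close to 2,2-dimethylchromans in strong acid and do not survive electrophilic halogenation or hydrogenation, and the catechol, which is oxidised in basic, aerated media. The real difficulty is regiocontrol: C8 against C6 on ring A, a linear against a 1,1-dimethylallyl chain on both rings, and one O-methyl group among five oxygens, which rules out methyl ethers as phenol protection. The 5-OH is hydrogen-bonded to the C4 carbonyl and is the least reactive phenol, so it can be left free while the other three are masked. The key step exploits the position of C4 between C4a, a ring A carbon flanked by the oxygenated carbons C5 and C8a, and the methoxy-bearing C3: C4 can enter as carbon monoxide between an aryl iodide at C4a and the enolate carbon of a ring B ketone that already holds C2, C3 and the 3-methoxy group.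

## Logic of the disconnections

26 from 25. The last bonds cut are the three acetal O–CH2 bonds on O7, O3' and O4'. These oxygens must be blocked while the ring A chain is put in place, and acetals come off without loss of the 3-methoxy group. Nothing is simplified in the skeleton; the gain is that the three more reactive phenols are told apart from the 5-OH. The forward step must cleave acetals by acid without protonating the two alkenes that lie ortho to the freed hydroxyls.

25 from 22. The C8–CH2 bond of the ring A chain is cut and the chain is returned to O5. Direct C-alkylation cannot tell C8 from C6, whereas a chain on O5 reaches C8 only through two [3,3] shifts, to C6 with inversion (23) and on to C8 with a second inversion (24), so that position and linear form are both set. A regiochemical C–C bond formation thus becomes the isomerisation of an ether. The forward step requires the second shift to be faster than enolisation of 23, and O7 to be blocked.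

22 from 21 and 10. The O5–CH2 bond is cut. In 21 the 5-OH is the only free hydroxyl, so no choice between oxygens is needed, and a five-carbon chain is removed as a commercial building block. The demand is an O-alkylation of a hydrogen-bonded, hindered phenol that goes to completion.

21 from 20 and 2. Three acetal O–C bonds are cut. The reason is the built-in difference between the chelated 5-OH and the other three phenols, which lets one reagent distinguish them; no protecting group then has to be carried selectively through the ring closure. The forward step must stop at three acetals.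

20 from 18. The O1–C2 bond and the C2=C3 double bond of ring C are cut, and the five phenols are masked. Ring C disappears and the heterocycle becomes two arenes joined by a three-carbon chain. Because the ring A carbonyl of 18 is flanked by two identical oxygens, only one chromenone can form. The forward step must unmask the ortho oxygens and dehydrate in acid while the ring B chain is already present.

18 from 5, 16 and 15. The two bonds at C4 are cut, C4a–C4 and C4–C3. Here the molecule divides into a ring A part, a ring B part that already holds C2, C3 and the methoxy group, and a single carbon; one piece is symmetric and another has a single reactive site. The forward step must insert 16 between the aryl carbon of 5 and the enolate carbon of 15 and must not join them directly.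

5 from 3, and 3 from 1 and 2. The C–I bond and the three acetal O–C bonds are cut. The threefold symmetry of 1 is kept, so metalation can occur at one kind of carbon only. The demand is O- rather than C-alkylation of 1.

15 from 12 and 13. The bond between ring B and the carbonyl carbon is cut into an aryl anion equivalent and an acyl cation equivalent. This brings in C2, C3 and the methoxy group as one commercial unit and avoids any later α-functionalisation of a ketone. The forward step needs an acyl donor that takes up one aryl anion only.

12 from 9 and 10. The C5'–CH2 bond is cut into an aryl anion and an allyl cation equivalent. An ether on O4' is not used, since its ortho [3,3] shift would deliver the branched isomer to C5'. The demand is twofold: the metal must be placed at the bromine next to oxygen, and the allyl unit must be attacked at its primary end.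

9 from 8 and 2, and 8 from 6. Two acetal O–C bonds are cut, and one phenolic C–O bond is traced back to the C–CHO bond of 6. The gain is a commercial arene in which both halogens and one oxygen already sit at the right carbons. The forward step is an oxidative replacement of formyl by hydroxyl.

## Other disconnections considered

Alternative 1: The cut takes ring A apart at C7–C8, C6–C7 and C4a–C8a, so that the ring is made, with its chain already on C8, from 3-ethoxycyclobut-2-en-1-one A2 and the silyloxyalkyne triisopropyl(5-methylhex-4-en-1-ynyloxy)silane A3. In the forward direction heating would open A2 to a vinylketene, which adds across the electron-rich triple bond of A3. The new cyclobutenone opens again, and the dienylketene closes by a six-electron electrocyclisation and tautomerises to the pentasubstituted phenol A1.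
- In its favour: the chain is linear and on C8 by construction, so neither the C8/C6 question nor the linear/branched question arises. The three ring A oxygens emerge with three different substituents in one thermal, metal-free operation that an isolated trisubstituted alkene should tolerate.
- Against it here: A1 is only ring A. C4, C3, C2 and ring B must still be attached, and the acyl group must go to C4a although C6 is activated just as strongly by two flanking oxygens, so the regiochemical question moves from the chain to the acylation. The O5 ethyl ether must be cleaved at the very end with a boron or aluminium halide in the presence of two ortho-prenylphenol units and the 3-methoxy group. A3 needs several steps, whereas ring A of the chosen plan costs two steps from 1.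
- Comparison: on structure the alternative is the better of the two in one respect, the placement of the C8 chain, which in the chosen plan rests on step 11. On mechanism the pericyclic cascade and the palladium cycle of step 7 are equals in precedent, but the cascade solves a sub-problem whereas step 7 joins all three parts of the skeleton at once. On step economy the alternative is expected to be clearly longer, since the endgame it spares (steps 9 to 11) is outweighed by the synthesis of A3, a separate construction of the C4 ketone and a hard final dealkylation.

Alternative 2: The cut is the C4–C4a bond of ring C. The precursor is the (E)-3-aryl-3-aryloxy-2-methoxyacrylic acid A4, in which the carboxyl and aryloxy groups are on the same side of the double bond. Its acid chloride would acylate the aryloxy ring at C4a, the only ortho carbon that is not substituted, and so close ring C to the tetra-O-allyl flavone A5.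
- In its favour: both chains are in place before the heterocycle exists. The ring closure has a single possible site, so its regiochemistry is the equal of the symmetric cyclodehydration of step 8. The four allyl ethers of A5 could be removed with a zerovalent palladium catalyst and a mild allyl acceptor under nearly neutral conditions; this is better than the chosen plan, whose final step exposes two ortho-prenylphenols to acid.
- Against it here: acid chloride formation and Friedel–Crafts acylation mean hydrogen halide and a Lewis acid in the presence of two trisubstituted alkenes and four allyl aryl ethers, exactly the groups that add acid, cyclise or are cleaved under such conditions. A4 is a tetrasubstituted push-pull alkene whose geometry must be set and held, since only one isomer can cyclise. Its aryloxy part is a 2-prenylphloroglucinol with differentiated oxygens, so the problem of placing the ring A chain returns at an earlier stage.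
- Comparison: in convergence the two plans are equal (two aryl fragments and a small linking unit). Mechanistically the chosen plan keeps the alkene under basic, palladium-catalysed conditions at the bond-forming stage, whereas the alternative needs strongly electrophilic conditions at its most functionalised stage. In step count the alternative is likely to be equal at best, because what it saves after ring closure it spends on the differentiated phenol and on the stereodefined acid A4.

Alternative 3: The cut is at the two trisubstituted double bonds: each CH=C(CH3)2 unit is traced back to a terminal CH=CH2 unit, so the precursor is the 8,5'-diallyl tetraacetate A6. In the forward direction A6 and an excess of 2-methylbut-2-ene A7 would be treated with a ruthenium benzylidene catalyst bearing an N-heterocyclic carbene ligand. Two cross-metatheses, each releasing a volatile three-carbon alkene, would give the tetraacetate A8 of the target, and mild methanolysis would finish.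
- In its favour: the acid-sensitive chains appear only in the penultimate step, so the flavone can be built and cyclised under conditions that an allyl group, which forms no tertiary cation, tolerates far better. Allyl groups are put on carbon by ordinary ortho-Claisen shifts, in which inversion of a symmetrical allyl unit is invisible. The last deprotection is basic and not acidic. On these three points the alternative is better than the chosen plan, which carries the ring B chain through an acidic step.
- Against it here: the metathesis says nothing about how the flavone core is assembled, so it replaces the endgame and the fragment syntheses but not the strategy. The C8 allyl group would still be delivered by a [3,3] shift from O7 that must choose C8 over C6, so the main regiochemical question of the chosen plan is equalled, not removed. Ruthenium hydride species can move the allyl double bond into conjugation with the arene, which would shorten the chain by one carbon after metathesis. The change to acetate protection costs extra steps.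
- Comparison: in mechanism and precedent the two are equals, both being established catalytic reactions applied to new substrates. In structure the alternative treats the sensitive groups more gently. In step economy it is expected to be about equal or slightly longer, since two O-allylations, two Claisen shifts and an acetylation precede the metathesis. The two ideas are compatible, and the metathesis is held in reserve in the chosen plan.

Key step: step 7

Remark: the ring B chain is attached by SN2 coupling of an aryl-metal species with 10 and not by a sigmatropic shift from O4', because an ortho-Claisen shift of an O-prenyl ether would place the branched 1,1-dimethylallyl isomer on C5'; 3,5-dibromo-2-hydroxybenzaldehyde and N,2-dimethoxy-N-methylacetamide are taken to be commercial.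

## Route

Step 1
Reactants: 1 phloroglucinol (benzene-1,3,5-triol); 2 chloromethyl methyl ether
Product: 3 1,3,5-tris(methoxymethoxy)benzene
Conditions: NaH, MOMCl, DMF, 0 °C to rt
Reagents that add atoms: chloromethyl methyl ether 2, COCCl
Why: Threefold Williamson-type O-alkylation of the sodium phenoxide; the hard chloromethyl ether and the polar aprotic solvent favour O- over C-alkylation of the phloroglucinol anion.

Step 2
Reactants: 3 1,3,5-tris(methoxymethoxy)benzene
Product: 5 2-iodo-1,3,5-tris(methoxymethoxy)benzene, via aryllithium 4 (not isolated)
Conditions: n-BuLi, THF, 0 °C; then I2, −78 °C to rt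
Reagents that add atoms: iodine, II
Why: Directed ortho-metalation: every ring carbon lies between two coordinating OCH2OCH3 groups and all three are equivalent, so a single monolithio species 4 forms; iodinolysis of the C–Li bond places iodine between two identical oxygens.

Step 3
Reactants: 6 3,5-dibromo-2-hydroxybenzaldehyde
Product: 8 3,5-dibromobenzene-1,2-diol, via aryl formate 7 (not isolated)
Conditions: 30% aq. H2O2, NaOH, H2O–THF, 0 °C to rt; then aq. HCl
Reagents that add atoms: hydrogen peroxide, OO
Why: Dakin oxidation: hydroperoxide adds to the aldehyde, the phenoxide-bearing aryl group migrates to oxygen to give formate 7, and the formate is saponified in the same basic medium; the result is a catechol with bromine at exactly the two carbons needed.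

Step 4
Reactants: 8 3,5-dibromobenzene-1,2-diol; 2 chloromethyl methyl ether
Product: 9 1,5-dibromo-2,3-bis(methoxymethoxy)benzene
Conditions: NaH, MOMCl, DMF, 0 °C to rt
Reagents that add atoms: chloromethyl methyl ether 2, COCCl
Why: Williamson-type O-alkylation of both phenoxides; the acetals later stabilise the ortho-lithium species and withstand all basic and organometallic steps.

Step 5
Reactants: 9 1,5-dibromo-2,3-bis(methoxymethoxy)benzene; 10 1-bromo-3-methylbut-2-ene (prenyl bromide)
Product: 12 5-bromo-1,2-bis(methoxymethoxy)-3-(3-methylbut-2-enyl)benzene, via aryllithium 11 (not isolated)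
Conditions: n-BuLi (1.0 equiv), THF, −78 °C; CuBr·SMe2 (1.0 equiv), −78 to −40 °C; prenyl bromide, −78 to 0 °C
Reagents that add atoms: 1-bromo-3-methylbut-2-ene 10, CC(C)=CCBr
Why: Bromine–lithium exchange settles at the bromine ortho to an OCH2OCH3 group because aryllithium 11 is stabilised by induction and chelation, and exchange at the other bromine equilibrates to 11 through ArLi/ArBr exchange. Transmetalation to copper and SN2 coupling at the unhindered primary terminus of the allylic bromide gives the linear chain.

Step 6
Reactants: 12 5-bromo-1,2-bis(methoxymethoxy)-3-(3-methylbut-2-enyl)benzene; 13 N,2-dimethoxy-N-methylacetamide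
Product: 15 1-[3,4-bis(methoxymethoxy)-5-(3-methylbut-2-enyl)phenyl]-2-methoxyethanone, via aryllithium 14 (not isolated)
Conditions: n-BuLi, THF, −78 °C; then MeOCH2C(O)N(OMe)Me, −78 to 0 °C; aq. NH4Cl
Reagents that add atoms: N,2-dimethoxy-N-methylacetamide 13, COCC(=O)N(C)OC
Why: A second bromine–lithium exchange is followed by Weinreb ketone synthesis; the chelated tetrahedral intermediate holds until work-up, so the ketone is not attacked twice. The methoxyacetyl unit delivers C2, C3 and the 3-methoxy group of the flavone in one piece.

Step 7
Reactants: 5 2-iodo-1,3,5-tris(methoxymethoxy)benzene; 16 carbon monoxide; 15 1-[3,4-bis(methoxymethoxy)-5-(3-methylbut-2-enyl)phenyl]-2-methoxyethanone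
Product: 18 2-methoxy-1-[2,4,6-tris(methoxymethoxy)phenyl]-3-[3,4-bis(methoxymethoxy)-5-(3-methylbut-2-enyl)phenyl]propane-1,3-dione, via sodium enolate 17 (not isolated)
Conditions: 15 (2 equiv), NaN(SiMe3)2 (2 equiv), THF, 0 °C; then 5 (1 equiv), Pd(dba)2 (5 mol %), Ph2P(CH2)3PPh2 (6 mol %), CO (1 atm, released ex situ in a sealed two-chamber vessel), THF, 80 °C; aq. NH4Cl
Reagents that add atoms: carbon monoxide 16, [C-]#[O+]
Why: Zerovalent palladium, formed from Pd(dba)2 and the diphosphine, inserts into the C–I bond of 5; CO inserts into the aryl–palladium bond to give an aroylpalladium iodide, the sodium enolate 17 displaces iodide, and reductive elimination from the carbon-bound enolate forges C4–C3 and returns zerovalent palladium. The diketone is at once deprotonated by the second equivalent of 17, which drives the reaction and protects 18 from a second acylation; the ketone 15 released in this way is recovered. The closest known reaction type is the palladium-catalysed carbonylative α-arylation of aryl ketones with aryl iodides to give 1,3-diketones. No ring is closed; the only new stereocentre, the methoxy-bearing carbon between the two carbonyl groups, is enolisable, is left racemic and becomes the sp2 carbon C3 in step 8. The selectivity required is carbonylative over direct α-arylation: the two ortho OCH2OCH3 groups of 5 retard the crowded direct C–C reductive elimination, the electron-rich aryl group migrates readily onto CO, and a CO atmosphere with a chelating diphosphine keeps the aroyl complex as the resting state. Regiochemistry is fixed on the ketone side because 15 has one enolisable position and on ring A because 5 derives from a threefold-symmetric arene. Premixing 15 with the base leaves no free amide to intercept the aroylpalladium species.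

Step 8
Reactants: 18 2-methoxy-1-[2,4,6-tris(methoxymethoxy)phenyl]-3-[3,4-bis(methoxymethoxy)-5-(3-methylbut-2-enyl)phenyl]propane-1,3-dione
Product: 20 2-[3,4-dihydroxy-5-(3-methylbut-2-enyl)phenyl]-5,7-dihydroxy-3-methoxychromen-4-one, via pentahydroxy diketone 19 (not isolated)
Conditions: 3 M aq. HCl–MeOH (1:5), 50 °C
Reagents that add atoms: none
Why: Acid-catalysed transacetalisation to methanol removes all five acetals to give 19; either of the two equivalent ortho hydroxyls adds to the ring B carbonyl and the hemiketal loses water to the conjugated chromen-4-one, as in the last stage of a Baker–Venkataraman flavone synthesis. The temperature is kept moderate so that the C5' chain next to the free 4'-OH is not protonated.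

Step 9
Reactants: 20 2-[3,4-dihydroxy-5-(3-methylbut-2-enyl)phenyl]-5,7-dihydroxy-3-methoxychromen-4-one; 2 chloromethyl methyl ether
Product: 21 2-[3,4-bis(methoxymethoxy)-5-(3-methylbut-2-enyl)phenyl]-5-hydroxy-3-methoxy-7-(methoxymethoxy)chromen-4-one
Conditions: MOMCl (3.3 equiv), K2CO3, acetone, 0 °C to rt, N2
Reagents that add atoms: chloromethyl methyl ether 2, COCCl
Why: The 5-OH is locked in a hydrogen bond to the C4 carbonyl and is far less nucleophilic than the 7-, 3'- and 4'-phenoxides, so a weak base and three equivalents of the chloromethyl ether should acetalise only those three (selective Williamson-type protection).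

Step 10
Reactants: 21 2-[3,4-bis(methoxymethoxy)-5-(3-methylbut-2-enyl)phenyl]-5-hydroxy-3-methoxy-7-(methoxymethoxy)chromen-4-one; 10 1-bromo-3-methylbut-2-ene
Product: 22 2-[3,4-bis(methoxymethoxy)-5-(3-methylbut-2-enyl)phenyl]-3-methoxy-7-(methoxymethoxy)-5-(3-methylbut-2-enyloxy)chromen-4-one
Conditions: prenyl bromide (excess), K2CO3, acetone, reflux
Reagents that add atoms: 1-bromo-3-methylbut-2-ene 10, CC(C)=CCBr
Why: Williamson O-alkylation of the one remaining, chelated phenol with an excess of the reactive allylic bromide under more forcing conditions; the carbonate base is too weak to generate a carbon nucleophile, so the chain goes to oxygen.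

Step 11
Reactants: 22 2-[3,4-bis(methoxymethoxy)-5-(3-methylbut-2-enyl)phenyl]-3-methoxy-7-(methoxymethoxy)-5-(3-methylbut-2-enyloxy)chromen-4-one
Product: 25 2-[3,4-bis(methoxymethoxy)-5-(3-methylbut-2-enyl)phenyl]-5-hydroxy-3-methoxy-7-(methoxymethoxy)-8-(3-methylbut-2-enyl)chromen-4-one, via ortho dienone 23 (not isolated), via para dienone 24 (not isolated)
Conditions: Eu(fod)3 (10 mol %), NaHCO3, PhCl, 85 °C
Reagents that add atoms: none
Why: Eu(fod)3 binds the C4 carbonyl and O5 and lowers the barrier of the aromatic Claisen shift to C6 (dienone 23, chain branched); a Cope shift from C6 to C8 follows (dienone 24, chain linear again) and enolisation restores ring A, a para-Claisen–Cope sequence precedented for 5-O-prenyl flavonoids. NaHCO3 removes traces of acid that would enolise 23 before the second shift; the transient stereocentres at C6 and C8 vanish on aromatisation.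

Step 12
Reactants: 25 2-[3,4-bis(methoxymethoxy)-5-(3-methylbut-2-enyl)phenyl]-5-hydroxy-3-methoxy-7-(methoxymethoxy)-8-(3-methylbut-2-enyl)chromen-4-one
Product: 26 2-[3,4-dihydroxy-5-(3-methylbut-2-enyl)phenyl]-5,7-dihydroxy-3-methoxy-8-(3-methylbut-2-enyl)chromen-4-one
Conditions: 3 M aq. HCl–MeOH (1:5), 45 °C, stopped at full conversion
Reagents that add atoms: none
Why: Acid-catalysed methanolysis of the three aryl acetals; dilute acid at moderate temperature suffices for aryl methoxymethyl ethers and the exposure is kept short so that neither chain cyclises onto its ortho hydroxyl. The 3-methoxy group is a true ether and is untouched.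

## Compound list

1 | phloroglucinol (benzene-1,3,5-triol) | Oc1cc(O)cc(O)c1 | starting material
2 | chloromethyl methyl ether | COCCl | starting material
3 | 1,3,5-tris(methoxymethoxy)benzene | COCOc1cc(OCOC)cc(OCOC)c1 | intermediate
4 | [2,4,6-tris(methoxymethoxy)phenyl]lithium (not isolated) | [Li]c1c(OCOC)cc(OCOC)cc1OCOC | intermediate
5 | 2-iodo-1,3,5-tris(methoxymethoxy)benzene | COCOc1cc(OCOC)c(I)c(OCOC)c1 | intermediate
6 | 3,5-dibromo-2-hydroxybenzaldehyde | O=Cc1cc(Br)cc(Br)c1O | starting material
7 | 3,5-dibromo-2-hydroxyphenyl formate (not isolated) | O=COc1cc(Br)cc(Br)c1O | intermediate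
8 | 3,5-dibromobenzene-1,2-diol | Oc1cc(Br)cc(Br)c1O | intermediate
9 | 1,5-dibromo-2,3-bis(methoxymethoxy)benzene | COCOc1cc(Br)cc(Br)c1OCOC | intermediate
10 | 1-bromo-3-methylbut-2-ene (prenyl bromide) | CC(C)=CCBr | starting material
11 | [5-bromo-2,3-bis(methoxymethoxy)phenyl]lithium (not isolated) | COCOc1cc(Br)cc([Li])c1OCOC | intermediate
12 | 5-bromo-1,2-bis(methoxymethoxy)-3-(3-methylbut-2-enyl)benzene | COCOc1cc(Br)cc(CC=C(C)C)c1OCOC | intermediate
13 | N,2-dimethoxy-N-methylacetamide | COCC(=O)N(C)OC | starting material
14 | [3,4-bis(methoxymethoxy)-5-(3-methylbut-2-enyl)phenyl]lithium (not isolated) | COCOc1cc([Li])cc(CC=C(C)C)c1OCOC | intermediate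
15 | 1-[3,4-bis(methoxymethoxy)-5-(3-methylbut-2-enyl)phenyl]-2-methoxyethanone | COCC(=O)c1cc(OCOC)c(OCOC)c(CC=C(C)C)c1 | intermediate
16 | carbon monoxide | [C-]#[O+] | starting material
17 | sodium 1-[3,4-bis(methoxymethoxy)-5-(3-methylbut-2-enyl)phenyl]-2-methoxyethenolate (not isolated; double-bond geometry not defined) | [Na+].COC=C([O-])c1cc(OCOC)c(OCOC)c(CC=C(C)C)c1 | intermediate
18 | 2-methoxy-1-[2,4,6-tris(methoxymethoxy)phenyl]-3-[3,4-bis(methoxymethoxy)-5-(3-methylbut-2-enyl)phenyl]propane-1,3-dione (racemic, enolisable) | COCOc1cc(OCOC)c(C(=O)C(OC)C(=O)c2cc(OCOC)c(OCOC)c(CC=C(C)C)c2)c(OCOC)c1 | intermediate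
19 | 1-[3,4-dihydroxy-5-(3-methylbut-2-enyl)phenyl]-2-methoxy-3-(2,4,6-trihydroxyphenyl)propane-1,3-dione (not isolated; racemic) | COC(C(=O)c1c(O)cc(O)cc1O)C(=O)c1cc(O)c(O)c(CC=C(C)C)c1 | intermediate
20 | 2-[3,4-dihydroxy-5-(3-methylbut-2-enyl)phenyl]-5,7-dihydroxy-3-methoxychromen-4-one | COc1c(-c2cc(O)c(O)c(CC=C(C)C)c2)oc2cc(O)cc(O)c2c1=O | intermediate
21 | 2-[3,4-bis(methoxymethoxy)-5-(3-methylbut-2-enyl)phenyl]-5-hydroxy-3-methoxy-7-(methoxymethoxy)chromen-4-one | COc1c(-c2cc(OCOC)c(OCOC)c(CC=C(C)C)c2)oc2cc(OCOC)cc(O)c2c1=O | intermediate
22 | 2-[3,4-bis(methoxymethoxy)-5-(3-methylbut-2-enyl)phenyl]-3-methoxy-7-(methoxymethoxy)-5-(3-methylbut-2-enyloxy)chromen-4-one | COc1c(-c2cc(OCOC)c(OCOC)c(CC=C(C)C)c2)oc2cc(OCOC)cc(OCC=C(C)C)c2c1=O | intermediate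
23 | 2-[3,4-bis(methoxymethoxy)-5-(3-methylbut-2-enyl)phenyl]-3-methoxy-7-(methoxymethoxy)-6-(2-methylbut-3-en-2-yl)-6H-chromene-4,5-dione (not isolated; racemic) | COC1=C(c2cc(OCOC)c(OCOC)c(CC=C(C)C)c2)OC2=C(C1=O)C(=O)C(C(C)(C)C=C)C(OCOC)=C2 | intermediate
24 | 2-[3,4-bis(methoxymethoxy)-5-(3-methylbut-2-enyl)phenyl]-3-methoxy-7-(methoxymethoxy)-8-(3-methylbut-2-enyl)-8H-chromene-4,5-dione (not isolated; racemic) | COC1=C(c2cc(OCOC)c(OCOC)c(CC=C(C)C)c2)OC2=C(C1=O)C(=O)C=C(OCOC)C2CC=C(C)C | intermediate
25 | 2-[3,4-bis(methoxymethoxy)-5-(3-methylbut-2-enyl)phenyl]-5-hydroxy-3-methoxy-7-(methoxymethoxy)-8-(3-methylbut-2-enyl)chromen-4-one | COc1c(-c2cc(OCOC)c(OCOC)c(CC=C(C)C)c2)oc2c(CC=C(C)C)c(OCOC)cc(O)c2c1=O | intermediate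
26 | 2-[3,4-dihydroxy-5-(3-methylbut-2-enyl)phenyl]-5,7-dihydroxy-3-methoxy-8-(3-methylbut-2-enyl)chromen-4-one (5,7,3',4'-tetrahydroxy-3-methoxy-8,5'-diprenylflavone; no stereocentre) | COc1c(-c2cc(O)c(O)c(CC=C(C)C)c2)oc2c(CC=C(C)C)c(O)cc(O)c2c1=O | target

## Step count and least certain steps

Total step count: 12. Longest linear sequence: 10 steps (steps 3 to 12, from 6); the ring A branch (steps 1 and 2) joins at step 7.

**Step 7 (key step).**
- What may go wrong: slow CO uptake by the crowded arylpalladium iodide, or slow reductive elimination from the hindered aroylpalladium enolate, so that direct α-arylation, reduction of the C–I bond or O-acylation of the enolate takes over. The cause is the double ortho substitution of 5 combined with an α-alkoxy enolate that is less nucleophilic at carbon than a simple one.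
- Fallback, from 3 and 15 back to 18: the same two bonds are made one after the other by polar chemistry. Lithiation of 3 as in step 2 and quenching with N,N-dimethylformamide should give 2,4,6-tris(methoxymethoxy)benzaldehyde F1 (C4a–C4 formed). Addition of the lithium enolate of 15 (LiN(SiMe3)2, THF, −78 °C) to F1 should give the aldol 3-hydroxy-2-methoxy-1-[3,4-bis(methoxymethoxy)-5-(3-methylbut-2-enyl)phenyl]-3-[2,4,6-tris(methoxymethoxy)phenyl]propan-1-one F2 as a mixture of diastereomers (C4–C3 formed). Oxidation of the secondary alcohol with Dess–Martin periodinane in NaHCO3-buffered CH2Cl2 makes the diastereomer mixture irrelevant and rejoins the route at 18.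

**Step 5.**
- What may go wrong: exchange at the wrong bromine or at both (loss of site selectivity through local excess of n-BuLi or incomplete equilibration), and attack of the arylcopper species at the tertiary end of the allyl unit (allylic transposition to the branched chain). Both arise because two similar C–Br bonds and an ambident electrophile are involved.
- Fallback, from 9 back to 12: the aryl-metal species (11, or the arylmagnesium analogue from i-PrMgCl·LiCl) is trapped with allyl bromide, whose two termini are identical, to give 5-bromo-1,2-bis(methoxymethoxy)-3-(prop-2-enyl)benzene F3. Cross-metathesis of F3 with excess 2-methylbut-2-ene and the second-generation Grubbs catalyst RuCl2(=CHPh)(PCy3)(H2IMes) in CH2Cl2 at 40 °C then converts the allyl group into the 3-methylbut-2-enyl group and rejoins the route at 12.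

**Step 8.**
- What may go wrong: protonation of the ring B alkene during the heated acid treatment, followed by capture of the tertiary cation by the adjacent 4'-OH or by the solvent. The cause is that ring closure needs more heat than acetal cleavage.
- Fallback, from 18 back to 20: the two tasks are separated. Methanolic HCl at room temperature is used only to cleave the acetals, and 19 is isolated. Ring closure with loss of water is then carried out in NaOAc-buffered acetic acid at 90 °C, a medium too weakly acidic to protonate a trisubstituted alkene. No new compound is involved.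

**Step 11.**
- What may go wrong: enolisation of the ortho dienone 23 before the Cope shift, which would leave the chain on C6 in its branched form, and Lewis-acid ionisation of the allylic C–O bond with loss of the chain. The cause is that the second [3,3] shift competes with a fast proton transfer.
- Fallback, from 20 to 26: the chain is built on C8 by an allyl shift from O7 followed by metathesis.
  - Exhaustive acetylation (Ac2O, pyridine, catalytic 4-dimethylaminopyridine) should give 5,7-diacetoxy-2-[3,4-diacetoxy-5-(3-methylbut-2-enyl)phenyl]-3-methoxychromen-4-one F4.
  - Thiophenol with imidazole in N-methylpyrrolidone at 0 °C should remove the most labile 7-O-acetyl group to give 5-acetoxy-2-[3,4-diacetoxy-5-(3-methylbut-2-enyl)phenyl]-7-hydroxy-3-methoxychromen-4-one F5.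
  - Mitsunobu reaction with allyl alcohol (PPh3, diisopropyl azodicarboxylate, THF) should give 5-acetoxy-2-[3,4-diacetoxy-5-(3-methylbut-2-enyl)phenyl]-3-methoxy-7-(prop-2-enyloxy)chromen-4-one F6.
  - Thermal Claisen rearrangement (N,N-diethylaniline, 190 °C) should favour C8, the C7–C8 bond having the higher double-bond character in benzopyranones, to give 5-acetoxy-2-[3,4-diacetoxy-5-(3-methylbut-2-enyl)phenyl]-7-hydroxy-3-methoxy-8-(prop-2-enyl)chromen-4-one F7.
  - Cross-metathesis with excess 2-methylbut-2-ene and the second-generation Grubbs catalyst RuCl2(=CHPh)(PCy3)(H2IMes), in which the ring B chain can only be regenerated, should give 5-acetoxy-2-[3,4-diacetoxy-5-(3-methylbut-2-enyl)phenyl]-7-hydroxy-3-methoxy-8-(3-methylbut-2-enyl)chromen-4-one F8.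
  - Methanolysis (K2CO3, MeOH, 0 °C, argon, then mild acidification) returns to the route at 26.

**Step 12.**
- What may go wrong: acid-induced ring closure of either chain onto its ortho hydroxyl (7-OH with the C8 chain, 4'-OH with the C5' chain) while the last acetal is being cleaved. The product now contains two such pairs.
- Fallback, from 20 to 26: base-labile protection replaces the acetals, so that the final step is not acidic.
  - Controlled acetylation (Ac2O, 3.3 equiv, pyridine, 0 °C) should leave the chelated 5-OH free and give 7-acetoxy-2-[3,4-diacetoxy-5-(3-methylbut-2-enyl)phenyl]-5-hydroxy-3-methoxychromen-4-one F9.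
  - Mitsunobu etherification with 3-methylbut-2-en-1-ol (PPh3, diisopropyl azodicarboxylate, THF) should give 7-acetoxy-2-[3,4-diacetoxy-5-(3-methylbut-2-enyl)phenyl]-3-methoxy-5-(3-methylbut-2-enyloxy)chromen-4-one F10.
  - The Eu(fod)3-catalysed Claisen–Cope sequence should give 7-acetoxy-2-[3,4-diacetoxy-5-(3-methylbut-2-enyl)phenyl]-5-hydroxy-3-methoxy-8-(3-methylbut-2-enyl)chromen-4-one F11.
  - Methanolysis (K2CO3, MeOH, 0 °C, argon) returns to the route at 26.

## Further compounds

F1 | step 7 | 2,4,6-tris(methoxymethoxy)benzaldehyde | COCOc1cc(OCOC)c(C=O)c(OCOC)c1
F2 | step 7 | 3-hydroxy-2-methoxy-1-[3,4-bis(methoxymethoxy)-5-(3-methylbut-2-enyl)phenyl]-3-[2,4,6-tris(methoxymethoxy)phenyl]propan-1-one (racemic mixture of diastereomers) | COCOc1cc(OCOC)c(C(O)C(OC)C(=O)c2cc(OCOC)c(OCOC)c(CC=C(C)C)c2)c(OCOC)c1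
F3 | step 5 | 5-bromo-1,2-bis(methoxymethoxy)-3-(prop-2-enyl)benzene | COCOc1cc(Br)cc(CC=C)c1OCOC
F0 | step 8 | none | none
F4 | step 11 | 5,7-diacetoxy-2-[3,4-diacetoxy-5-(3-methylbut-2-enyl)phenyl]-3-methoxychromen-4-one | COc1c(-c2cc(OC(C)=O)c(OC(C)=O)c(CC=C(C)C)c2)oc2cc(OC(C)=O)cc(OC(C)=O)c2c1=O
F5 | step 11 | 5-acetoxy-2-[3,4-diacetoxy-5-(3-methylbut-2-enyl)phenyl]-7-hydroxy-3-methoxychromen-4-one | COc1c(-c2cc(OC(C)=O)c(OC(C)=O)c(CC=C(C)C)c2)oc2cc(O)cc(OC(C)=O)c2c1=O
F6 | step 11 | 5-acetoxy-2-[3,4-diacetoxy-5-(3-methylbut-2-enyl)phenyl]-3-methoxy-7-(prop-2-enyloxy)chromen-4-one | COc1c(-c2cc(OC(C)=O)c(OC(C)=O)c(CC=C(C)C)c2)oc2cc(OCC=C)cc(OC(C)=O)c2c1=O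
F7 | step 11 | 5-acetoxy-2-[3,4-diacetoxy-5-(3-methylbut-2-enyl)phenyl]-7-hydroxy-3-methoxy-8-(prop-2-enyl)chromen-4-one | COc1c(-c2cc(OC(C)=O)c(OC(C)=O)c(CC=C(C)C)c2)oc2c(CC=C)c(O)cc(OC(C)=O)c2c1=O
F8 | step 11 | 5-acetoxy-2-[3,4-diacetoxy-5-(3-methylbut-2-enyl)phenyl]-7-hydroxy-3-methoxy-8-(3-methylbut-2-enyl)chromen-4-one | COc1c(-c2cc(OC(C)=O)c(OC(C)=O)c(CC=C(C)C)c2)oc2c(CC=C(C)C)c(O)cc(OC(C)=O)c2c1=O
F9 | step 12 | 7-acetoxy-2-[3,4-diacetoxy-5-(3-methylbut-2-enyl)phenyl]-5-hydroxy-3-methoxychromen-4-one | COc1c(-c2cc(OC(C)=O)c(OC(C)=O)c(CC=C(C)C)c2)oc2cc(OC(C)=O)cc(O)c2c1=O
F10 | step 12 | 7-acetoxy-2-[3,4-diacetoxy-5-(3-methylbut-2-enyl)phenyl]-3-methoxy-5-(3-methylbut-2-enyloxy)chromen-4-one | COc1c(-c2cc(OC(C)=O)c(OC(C)=O)c(CC=C(C)C)c2)oc2cc(OC(C)=O)cc(OCC=C(C)C)c2c1=O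
F11 | step 12 | 7-acetoxy-2-[3,4-diacetoxy-5-(3-methylbut-2-enyl)phenyl]-5-hydroxy-3-methoxy-8-(3-methylbut-2-enyl)chromen-4-one | COc1c(-c2cc(OC(C)=O)c(OC(C)=O)c(CC=C(C)C)c2)oc2c(CC=C(C)C)c(OC(C)=O)cc(O)c2c1=O
A1 | alternative 1 | 5-ethoxy-2-(3-methylbut-2-enyl)-3-(triisopropylsilyloxy)phenol | CCOc1cc(O)c(CC=C(C)C)c(O[Si](C(C)C)(C(C)C)C(C)C)c1
A2 | alternative 1 | 3-ethoxycyclobut-2-en-1-one | CCOC1=CC(=O)C1
A3 | alternative 1 | triisopropyl(5-methylhex-4-en-1-ynyloxy)silane | CC(C)=CCC#CO[Si](C(C)C)(C(C)C)C(C)C
A4 | alternative 2 | (E)-3-[3,4-bis(prop-2-enyloxy)-5-(3-methylbut-2-enyl)phenyl]-3-[3,5-bis(prop-2-enyloxy)-2-(3-methylbut-2-enyl)phenoxy]-2-methoxyprop-2-enoic acid | CO/C(C(O)=O)=C(/Oc1cc(OCC=C)cc(OCC=C)c1CC=C(C)C)c1cc(OCC=C)c(OCC=C)c(CC=C(C)C)c1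
A5 | alternative 2 | 2-[3,4-bis(prop-2-enyloxy)-5-(3-methylbut-2-enyl)phenyl]-3-methoxy-8-(3-methylbut-2-enyl)-5,7-bis(prop-2-enyloxy)chromen-4-one | COc1c(-c2cc(OCC=C)c(OCC=C)c(CC=C(C)C)c2)oc2c(CC=C(C)C)c(OCC=C)cc(OCC=C)c2c1=O
A6 | alternative 3 | 5,7-diacetoxy-2-[3,4-diacetoxy-5-(prop-2-enyl)phenyl]-3-methoxy-8-(prop-2-enyl)chromen-4-one | COc1c(-c2cc(OC(C)=O)c(OC(C)=O)c(CC=C)c2)oc2c(CC=C)c(OC(C)=O)cc(OC(C)=O)c2c1=O
A7 | alternative 3 | 2-methylbut-2-ene | CC=C(C)C
A8 | alternative 3 | 5,7-diacetoxy-2-[3,4-diacetoxy-5-(3-methylbut-2-enyl)phenyl]-3-methoxy-8-(3-methylbut-2-enyl)chromen-4-one | COc1c(-c2cc(OC(C)=O)c(OC(C)=O)c(CC=C(C)C)c2)oc2c(CC=C(C)C)c(OC(C)=O)cc(OC(C)=O)c2c1=O
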